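**Retrosynthetic overview**
1. The last C–C bond and the side-chain stereocentre come from a stereospecific 1,2-alkenyl shift (semipinacol) of a β-mesyloxy carbinol, built from an (E)-alkenylalanate (alkyne carboalumination) and (R)-3-oxopentan-2-yl mesylate (from methyl (R)-lactate).
2. The α-methoxy-γ-pyranone (second ring) comes from an ethyl ketone plus 2-methylpropanedioyl dichloride, then O-methylation; the ethyl ketone comes from a nitrile and EtLi.
3. The diene with both ring stereocentres comes from reduction of a dienyl triflate, itself made by desymmetrising conjugate alkynylation of an achiral 4-cyano-2,4,6-trimethylcyclohexa-2,5-dienone (attack anti to the methyl group puts alkyne and nitrile cis).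
4. The dienone comes from IBX dehydrogenation of the cyclohexanone formed by an anionic double Michael annulation of 2-methylpent-1-en-3-one with methacrylonitrile (carbocycle first, pyranone second).

Assumption: 2-methylpent-1-en-3-one and 2-methylpropanedioyl dichloride are taken as catalogue chemicals, and step 3 is written for the ligand enantiomer that selects the required enone arm (both antipodes are equally available).

**Route**

Step 1
Reactants: 1 2-methylpent-1-en-3-one; 2 methacrylonitrile
Product: 5 1,3,5-trimethyl-4-oxocyclohexane-1-carbonitrile (diastereomer mixture), via lithium dienolate 3 (not isolated), via lithiated Michael adduct 4 (not isolated)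
Conditions: LDA (1.05 eq), THF, −78 °C, slow addition of 1; then 2, −78 °C → rt; aq. NH4Cl
Reagents that add atoms: none
Why: The kinetic α′-dienolate adds to methacrylonitrile and the resulting α-cyano carbanion closes onto the isopropenyl ketone by a 6-endo intramolecular Michael addition (stepwise anionic double Michael annulation); the stereocentres formed here are erased in step 2.

Step 2
Reactants: 5 1,3,5-trimethyl-4-oxocyclohexane-1-carbonitrile
Product: 6 1,3,5-trimethyl-4-oxocyclohexa-2,5-diene-1-carbonitrile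
Conditions: IBX (4 eq), DMSO, 80 °C
Reagents that add atoms: none
Why: IBX α,β-dehydrogenation on both sides of the ketone gives the cross-conjugated dienone, which cannot aromatise because C4 is quaternary and which is achiral with two enantiotopic enone arms.

Step 3
Reactants: 6 1,3,5-trimethyl-4-oxocyclohexa-2,5-diene-1-carbonitrile; 7 ethynyltrimethylsilane
Product: 10 (3R,4R)-4-cyano-2,4,6-trimethyl-3-[(trimethylsilyl)ethynyl]cyclohexa-1,5-dien-1-yl trifluoromethanesulfonate, via alkynylalane 8 (not isolated), via aluminium enolate 9 (not isolated)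
Conditions: 7, n-BuLi, Et2O, 0 °C, then Me2AlCl (gives 8); Ni(cod)2 (10 mol%), Ph-box (12 mol%, the antipode that gives 10), 6, t-BuOMe, −20 → 0 °C; then MeLi, THF, −78 °C; Comins' reagent, −78 → 0 °C
Reagents that add atoms: N-(5-chloropyridin-2-yl)bis(trifluoromethanesulfonimide) (Comins' reagent), FC(F)(F)S(=O)(=O)N(c1ccc(Cl)cn1)S(=O)(=O)C(F)(F)F
Why: Proposed new method: Ni(0)/bisoxazoline-catalysed conjugate alkynylation that desymmetrises the dienone (oxa-π-allyl nickel from the Al-activated enone, alkynyl transfer from aluminium, reductive elimination at the β-carbon), in which attack anti to the C4 methyl and syn to the small cyano group places alkyne and nitrile cis while the ligand selects one enantiotopic arm and so fixes both stereocentres, after which the regiodefined aluminium enolate is O-triflated as its ate complex; the closest known chemistry is the Ni/bisoxazoline-catalysed enantioselective addition of Me2AlC≡CSiMe3 to cyclohexenone and the Cu-catalysed desymmetrisation of 4,4-disubstituted cyclohexadienones with alkyl-metal reagents.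

Step 4
Reactants: 10 dienyl triflate
Product: 11 (1R,6S)-1,3,5-trimethyl-6-[(trimethylsilyl)ethynyl]cyclohexa-2,4-diene-1-carbonitrile
Conditions: Pd(OAc)2 (5 mol%), PPh3 (10 mol%), HCO2H, n-Bu3N, DMF, 60 °C
Reagents that add atoms: none
Why: Pd-catalysed formate reduction of the enol triflate (oxidative addition, decarboxylation of formate, C–H reductive elimination) unveils the 1,3-diene without touching the nitrile, the silylalkyne or either stereocentre.

Step 5
Reactants: 11 diene nitrile
Product: 13 1-[(1R,6S)-1,3,5-trimethyl-6-[(trimethylsilyl)ethynyl]cyclohexa-2,4-dien-1-yl]propan-1-one, via N-lithio ketimine 12 (not isolated)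
Conditions: EtLi (1.5 eq), Et2O, −78 → 0 °C; then 0.5 M aq. HCl, THF, 0 °C
Reagents that add atoms: ethyllithium, [Li]CC; water, O
Why: Organolithium addition to the non-enolisable tertiary nitrile stops at the N-lithio ketimine, which cold dilute acid hydrolyses to the ethyl ketone with no change at the adjacent quaternary centre.

Step 6
Reactants: 13 ethyl ketone; 14 2-methylpropanedioyl dichloride
Product: 16 4-hydroxy-3,5-dimethyl-6-[(1R,6S)-1,3,5-trimethyl-6-[(trimethylsilyl)ethynyl]cyclohexa-2,4-dien-1-yl]-2H-pyran-2-one, via silyl enol ether 15 (not isolated)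
Conditions: LiHMDS, TMSCl, THF, −78 → 0 °C; evaporate, pentane, filter; then 14, 2,6-di-tert-butylpyridine, Et2O, −78 °C → rt
Reagents that add atoms: none
Why: The ketone can enolise on one side only, its silyl enol ether is C-acylated by the malonyl dichloride and the enol oxygen then closes on the second acid chloride (Effenberger-type 4-hydroxy-2-pyranone synthesis), so the second ring is built on the quaternary carbon without touching the stereocentres.

Step 7
Reactants: 16 hydroxypyranone
Product: 18 2-[(1R,6S)-6-ethynyl-1,3,5-trimethylcyclohexa-2,4-dien-1-yl]-6-methoxy-3,5-dimethyl-4H-pyran-4-one, via silylalkyne methoxypyranone 17 (not isolated)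
Conditions: MeOTf (1.5 eq), CH2Cl2, 0 °C → rt; then MeOH, K2CO3, rt
Reagents that add atoms: methyl trifluoromethanesulfonate, COS(=O)(=O)C(F)(F)F
Why: The hard electrophile MeOTf alkylates the lactone carbonyl oxygen of the neutral 4-hydroxy-2-pyranone to give the 2-methoxy-4-pyranone after deprotonation, and K2CO3/MeOH then protodesilylates the alkyne in the same flask.

Step 8
Reactants: 19 methyl (R)-lactate
Product: 21 (R)-2-hydroxypentan-3-one, via Weinreb amide 20 (not isolated)
Conditions: MeNHOMe·HCl, i-PrMgCl (4 eq), THF, −20 → 0 °C; then EtMgBr (3 eq), 0 °C → rt; aq. NH4Cl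
Reagents that add atoms: ethylmagnesium bromide, CC[Mg]Br
Why: Magnesium-amide aminolysis of the ester gives the Weinreb amide, whose chelated adduct with EtMgBr prevents over-addition (Weinreb ketone synthesis), and no bond to the lactate stereocentre is broken.

Step 9
Reactants: 21 (R)-2-hydroxypentan-3-one
Product: 22 (R)-3-oxopentan-2-yl methanesulfonate
Conditions: MsCl, Et3N, CH2Cl2, −20 °C, 30 min
Reagents that add atoms: methanesulfonyl chloride, CS(=O)(=O)Cl
Why: O-Sulfonylation at low temperature proceeds with retention because only the O–H bond reacts.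

Step 10
Reactants: 18 terminal alkyne; 22 (R)-3-oxopentan-2-yl methanesulfonate
Product: 26 2-methoxy-3,5-dimethyl-6-[(1R,6S)-1,3,5-trimethyl-6-[(2E,4R)-4-methyl-5-oxohept-2-en-2-yl]cyclohexa-2,4-dien-1-yl]-4H-pyran-4-one, via alkenylalane 23 (not isolated), via lithium alanate 24 (not isolated), via mesyloxy alkoxide 25 (not isolated)
Conditions: Me3Al (3 eq), Cp2ZrCl2 (0.25 eq), H2O (1 eq), CH2Cl2, −20 °C; evaporate; n-BuLi, THF/hexane, −78 °C; 22, −78 °C; then Et3Al (3 eq), −78 → 0 °C; Rochelle salt
Reagents that add atoms: trimethylaluminium, C[Al](C)C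
Why: Zr-catalysed syn-methylalumination (Negishi) gives the (E)-alkenylalane, its ate complex adds to the activated ketone, and the aluminium alkoxide then undergoes a Suzuki–Tsuchihashi-type semipinacol rearrangement in which the alkenyl group makes a 1,2-shift anti to the departing mesylate, so the (R)-mesylate carbon is inverted into the (R)-configured α-methyl β,γ-unsaturated ketone with the (E)-alkene retained and no enolisation.

**Compound list**
1 | 2-methylpent-1-en-3-one | CCC(=O)C(C)=C | starting material
2 | methacrylonitrile | CC(=C)C#N | starting material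
3 | lithium 2-methylpenta-1,3-dien-3-olate | [Li]OC(=CC)C(C)=C | intermediate
4 | lithiated 2,4,6-trimethyl-5-oxohept-6-enenitrile | [Li+].C=C(C)C(=O)C(C)C[C-](C)C#N | intermediate
5 | 1,3,5-trimethyl-4-oxocyclohexane-1-carbonitrile (diastereomer mixture) | CC1CC(C)(C#N)CC(C)C1=O | intermediate
6 | 1,3,5-trimethyl-4-oxocyclohexa-2,5-diene-1-carbonitrile | CC1=CC(C)(C#N)C=C(C)C1=O | intermediate
7 | ethynyltrimethylsilane | C#C[Si](C)(C)C | starting material
8 | dimethyl[(trimethylsilyl)ethynyl]alumane | C[Al](C)C#C[Si](C)(C)C | intermediate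
9 | dimethylaluminium (3R,4R)-4-cyano-2,4,6-trimethyl-3-[(trimethylsilyl)ethynyl]cyclohexa-1,5-dien-1-olate | C[Si](C)(C)C#C[C@H]1C(C)=C(O[Al](C)C)C(C)=C[C@@]1(C)C#N | intermediate
10 | (3R,4R)-4-cyano-2,4,6-trimethyl-3-[(trimethylsilyl)ethynyl]cyclohexa-1,5-dien-1-yl trifluoromethanesulfonate | C[Si](C)(C)C#C[C@H]1C(C)=C(OS(=O)(=O)C(F)(F)F)C(C)=C[C@@]1(C)C#N | intermediate
11 | (1R,6S)-1,3,5-trimethyl-6-[(trimethylsilyl)ethynyl]cyclohexa-2,4-diene-1-carbonitrile | C[Si](C)(C)C#C[C@H]1C(C)=CC(C)=C[C@@]1(C)C#N | intermediate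
12 | N-lithio ketimine of 13 (ring configuration as in 11) | C[Si](C)(C)C#C[C@H]1C(C)=CC(C)=C[C@@]1(C)C(CC)=N[Li] | intermediate
13 | 1-[(1R,6S)-1,3,5-trimethyl-6-[(trimethylsilyl)ethynyl]cyclohexa-2,4-dien-1-yl]propan-1-one | C[Si](C)(C)C#C[C@H]1C(C)=CC(C)=C[C@@]1(C)C(=O)CC | intermediate
14 | 2-methylpropanedioyl dichloride | CC(C(Cl)=O)C(Cl)=O | starting material
15 | (Z)-trimethylsilyl enol ether of 13 (ring configuration as in 13) | C[Si](C)(C)C#C[C@H]1C(C)=CC(C)=C[C@@]1(C)/C(O[Si](C)(C)C)=C/C | intermediate
16 | 4-hydroxy-3,5-dimethyl-6-[(1R,6S)-1,3,5-trimethyl-6-[(trimethylsilyl)ethynyl]cyclohexa-2,4-dien-1-yl]-2H-pyran-2-one | C[Si](C)(C)C#C[C@H]1C(C)=CC(C)=C[C@@]1(C)C1=C(C)C(O)=C(C)C(=O)O1 | intermediate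
17 | 2-methoxy-3,5-dimethyl-6-[(1R,6S)-1,3,5-trimethyl-6-[(trimethylsilyl)ethynyl]cyclohexa-2,4-dien-1-yl]-4H-pyran-4-one | C[Si](C)(C)C#C[C@H]1C(C)=CC(C)=C[C@@]1(C)c1oc(OC)c(C)c(=O)c1C | intermediate
18 | 2-[(1R,6S)-6-ethynyl-1,3,5-trimethylcyclohexa-2,4-dien-1-yl]-6-methoxy-3,5-dimethyl-4H-pyran-4-one | C#C[C@H]1C(C)=CC(C)=C[C@@]1(C)c1oc(OC)c(C)c(=O)c1C | intermediate
19 | methyl (R)-lactate | C[C@@H](O)C(=O)OC | starting material
20 | (R)-2-hydroxy-N-methoxy-N-methylpropanamide | C[C@@H](O)C(=O)N(C)OC | intermediate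
21 | (R)-2-hydroxypentan-3-one | C[C@@H](O)C(=O)CC | intermediate
22 | (R)-3-oxopentan-2-yl methanesulfonate | C[C@@H](OS(C)(=O)=O)C(=O)CC | intermediate
23 | (E)-alkenyl(dimethyl)alumane from syn-methylalumination of 18 (Al trans to the ring; ring stereocentres as in 18) | C[Al](C)/C=C(\C)[C@H]1C(C)=CC(C)=C[C@@]1(C)c1oc(OC)c(C)c(=O)c1C | intermediate
24 | lithium butyl(dimethyl)alkenylalanate (ate complex of 23) | [Li+].CCCC[Al-](C)(C)/C=C(\C)[C@H]1C(C)=CC(C)=C[C@@]1(C)c1oc(OC)c(C)c(=O)c1C | intermediate
25 | lithium alkoxide of the tertiary β-mesyloxy alcohol from 24 and 22 (carbinol centre a mixture; mesylate carbon R; ring as in 18) | [Li+].CCC([O-])(/C=C(\C)[C@H]1C(C)=CC(C)=C[C@@]1(C)c1oc(OC)c(C)c(=O)c1C)[C@@H](C)OS(C)(=O)=O | intermediate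
26 | 2-methoxy-3,5-dimethyl-6-[(1R,6S)-1,3,5-trimethyl-6-[(2E,4R)-4-methyl-5-oxohept-2-en-2-yl]cyclohexa-2,4-dien-1-yl]-4H-pyran-4-one | CCC(=O)[C@H](C)/C=C(\C)[C@H]1C(C)=CC(C)=C[C@@]1(C)c1oc(OC)c(C)c(=O)c1C | target

**Step count and risk**
Total steps: 10. Longest linear sequence: 8 (steps 1–7, then 10).

Three steps most likely to fail:

Step 3 (the proposed new step; risks are low reactivity of the α-methylated enone arms and insufficient enantioselection). The fallback uses known chemistry, sets out from 6 and 7 and comes back at 10. The zinc acetylide from 7 (n-BuLi, ZnBr2) is added to 6 with TBSOTf promotion (Et2O/THF, −40 °C), again anti to the methyl group, to give the racemic cis silyl enol ether F3. CsF and PhNTf2 in DME convert it into the racemic dienyl triflate F4. Preparative SFC on a chiral stationary phase then delivers 10 (at most half of the material), so the enantiomer is obtained by resolution instead of catalysis.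

Step 10 (risks are interference of the Lewis-basic pyranone with Me3Al/zirconocene and epoxide closure of the alkoxide instead of the shift). The fallback sets out from 18 and comes back at 26. Carboalumination followed by iodinolysis (I2, THF, −30 °C) gives the (E)-vinyl iodide F5. I/Mg exchange (i-PrMgCl·LiCl, THF, −20 °C) and LaCl3·2LiCl-mediated addition to 22 at −78 °C give, after work-up, the isolated tertiary β-mesyloxy alcohol F6. Et3Al (3 eq) in CH2Cl2 at −78 → 0 °C then effects the 1,2-alkenyl shift on this isolated alcohol to give 26.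

Step 1 (risks are oligomerisation of methacrylonitrile and proton transfer stalling the second Michael addition). The fallback sets out from 2, uses commercial pentan-3-one in place of 1, and comes back at 5. The LDA enolate of pentan-3-one adds to 2 (THF, −78 °C) to give 2,4-dimethyl-5-oxoheptanenitrile F1. Paraformaldehyde with N-methylanilinium trifluoroacetate (THF, reflux) methylenates the only CH2 α-position to give 2,4,6-trimethyl-5-oxohept-6-enenitrile F2. Catalytic t-BuOK in t-BuOH/THF closes the ring by 6-endo Michael addition of the nitrile-stabilised carbanion to give 5.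

Further compounds
F1 | step 1 | 2,4-dimethyl-5-oxoheptanenitrile (diastereomer mixture) | CCC(=O)C(C)CC(C)C#N
F2 | step 1 | 2,4,6-trimethyl-5-oxohept-6-enenitrile (diastereomer mixture) | C=C(C)C(=O)C(C)CC(C)C#N
F3 | step 3 | racemic tert-butyldimethylsilyl enol ether corresponding to 9 (alkyne and nitrile cis) | C[Si](C)(C)C#C[C@H]1C(C)=C(O[Si](C)(C)C(C)(C)C)C(C)=C[C@@]1(C)C#N.C[Si](C)(C)C#C[C@@H]1C(C)=C(O[Si](C)(C)C(C)(C)C)C(C)=C[C@]1(C)C#N
F4 | step 3 | racemic 4-cyano-2,4,6-trimethyl-3-[(trimethylsilyl)ethynyl]cyclohexa-1,5-dien-1-yl trifluoromethanesulfonate (alkyne and nitrile cis) | C[Si](C)(C)C#C[C@H]1C(C)=C(OS(=O)(=O)C(F)(F)F)C(C)=C[C@@]1(C)C#N.C[Si](C)(C)C#C[C@@H]1C(C)=C(OS(=O)(=O)C(F)(F)F)C(C)=C[C@]1(C)C#N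
F5 | step 10 | 2-[(1R,6S)-6-[(E)-1-iodoprop-1-en-2-yl]-1,3,5-trimethylcyclohexa-2,4-dien-1-yl]-6-methoxy-3,5-dimethyl-4H-pyran-4-one | I/C=C(\C)[C@H]1C(C)=CC(C)=C[C@@]1(C)c1oc(OC)c(C)c(=O)c1C
F6 | step 10 | (2R,4E)-3-ethyl-3-hydroxy-5-(ring of 18)hex-4-en-2-yl methanesulfonate (carbinol centre a mixture; ring stereocentres as in 18) | CCC(O)(/C=C(\C)[C@H]1C(C)=CC(C)=C[C@@]1(C)c1oc(OC)c(C)c(=O)c1C)[C@@H](C)OS(C)(=O)=O
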